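## Retrosynthetic overview

1. Target 24 comes from C17 methylenation of ketone 23, which comes from O‑debenzylation of 22 and C15 oxidation of diol 21 (ring D ketone adjusted last).
2. Key step: 21 comes from the prochiral 1,5‑dialdehyde 19. A SmI2 ketyl at C11 (reversed polarity) adds to C9 of the unsaturated lactone, then the samarium enolate closes C8–C15 by aldol: ring C, then ring D, in one flask.
3. 19 comes from ozonolysis of cyclopentene 18, made from spirolactone 11 by C8 alkylation with iodide 13 and selenoxide elimination.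
4. Spirolactone 9 comes from formyl ketone 5 and methyl acrylate (C9–C10 bond), aldehyde reduction and lactonisation; C1 is reduced afterwards.
5. Ring A comes from 4,4‑dimethylcyclohexenone by asymmetric conjugate addition of BnOCH2 (C6) and formylation (C20). Ring order: A (bought), lactone, C, D.

Assumption: atoms are labelled with kaurane numbering (C1–C20; lactone C7–O–C20; enone C15/C16/C17).

## Route

Step 1
Reactants: 1 4,4-dimethylcyclohex-2-en-1-one; 2 benzyl chloromethyl ether
Product: 5 (3R,Z)-3-[(benzyloxy)methyl]-2-(hydroxymethylidene)-4,4-dimethylcyclohexan-1-one, via Grignard reagent 3 (not isolated), via magnesium enolate 4 (not isolated)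
Conditions: 2, Mg, THF, −20 °C; then 1, CuBr·SMe2 (5 mol%), 1-[2-(diphenylphosphanyl)ferrocenyl]ethyl(dicyclohexyl)phosphane (Josiphos, 6 mol%), t-BuOMe, −78 °C; then HCO2Et, −78 → 0 °C; 1 M HCl
Reagents that add atoms: ethyl formate, CCOC=O
Why: Proposed new method: the chiral diphosphine–copper complex transfers the CH2OBn group of 3 to one enantioface of the enone (sets C5; the ligand enantiomer is chosen to give the S adduct 4), and the regiodefined magnesium enolate is C‑formylated at C10 by Claisen condensation; closest known reaction type: copper/ferrocenyl‑diphosphine‑catalysed 1,4‑addition of alkyl Grignard reagents to cyclohexenones with enolate trapping.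

Step 2
Reactants: 5 (3R,Z)-3-[(benzyloxy)methyl]-2-(hydroxymethylidene)-4,4-dimethylcyclohexan-1-one; 6 methyl acrylate
Product: 7 methyl 3-[(1S,6R)-6-[(benzyloxy)methyl]-1-formyl-5,5-dimethyl-2-oxocyclohexyl]propanoate
Conditions: DBU (0.1 equiv), MeCN, 23 °C
Reagents that add atoms: none
Why: Michael addition of the 1,3‑dicarbonyl; the acrylate attacks C10 anti to the neighbouring C5 CH2OBn group, so C9 ends trans and the formyl carbon (C20) cis to C6.

Step 3
Reactants: 7 methyl 3-[(1S,6R)-6-[(benzyloxy)methyl]-1-formyl-5,5-dimethyl-2-oxocyclohexyl]propanoate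
Product: 9 (6S,7R)-7-[(benzyloxy)methyl]-8,8-dimethyl-2-oxaspiro[5.5]undecane-3,11-dione, via hydroxy ester 8 (not isolated)
Conditions: NaBH4 (0.3 equiv), MeOH/CH2Cl2, −78 °C; AcOH; then p-TsOH (5 mol%), PhMe, 60 °C
Reagents that add atoms: none
Why: Chemoselective borohydride reduction of the aldehyde in the presence of the ketone and ester, then acid‑catalysed lactonisation of the new C20 alcohol onto the unhindered C7 ester (the C1 ketone cannot compete, so the lactone regiochemistry is unambiguous); no new stereocentre.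

Step 4
Reactants: 9 (6S,7R)-7-[(benzyloxy)methyl]-8,8-dimethyl-2-oxaspiro[5.5]undecane-3,11-dione
Product: 10 (6S,7R,11S)-7-[(benzyloxy)methyl]-11-hydroxy-8,8-dimethyl-2-oxaspiro[5.5]undecan-3-one
Conditions: NaBH4, CeCl3·7H2O, MeOH, −40 °C
Reagents that add atoms: none
Why: Luche‑type borohydride reduction; the small hydride attacks C1 axially, anti to the axial C10–C20 bond, giving the equatorial 1S alcohol cis to C20.

Step 5
Reactants: 10 (6S,7R,11S)-7-[(benzyloxy)methyl]-11-hydroxy-8,8-dimethyl-2-oxaspiro[5.5]undecan-3-one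
Product: 11 (6S,7R,11S)-7-[(benzyloxy)methyl]-8,8-dimethyl-11-[(triethylsilyl)oxy]-2-oxaspiro[5.5]undecan-3-one
Conditions: Et3SiOTf, 2,6-lutidine, CH2Cl2, −78 → 0 °C
Reagents that add atoms: triethylsilyl trifluoromethanesulfonate, CC[Si](CC)(CC)OS(=O)(=O)C(F)(F)F
Why: Silyl ether formation protects the C1 hydroxyl (and prevents translactonisation) during the enolate steps; no stereocentre is touched.

Step 6
Reactants: 12 cyclopent-3-en-1-ylmethanol
Product: 13 4-(iodomethyl)cyclopent-1-ene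
Conditions: I2, PPh3, imidazole, CH2Cl2, 0 → 23 °C
Reagents that add atoms: iodine, II
Why: Appel iodination of a primary alcohol; the cyclopentene is a masked, symmetric pair of CH2CHO arms.

Step 7
Reactants: 11 (6S,7R,11S)-7-[(benzyloxy)methyl]-8,8-dimethyl-11-[(triethylsilyl)oxy]-2-oxaspiro[5.5]undecan-3-one; 13 4-(iodomethyl)cyclopent-1-ene
Product: 14 (6S,7R,11S)-7-[(benzyloxy)methyl]-4-(cyclopent-3-en-1-ylmethyl)-8,8-dimethyl-11-[(triethylsilyl)oxy]-2-oxaspiro[5.5]undecan-3-one (C4 epimers)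
Conditions: LiN(iPr)2, THF, −78 °C; then 13, DMPU, −78 → −30 °C
Reagents that add atoms: none
Why: Lactone enolate alkylation (substitution at the primary iodide) forms C8–C14; the C8 configuration is irrelevant because C8 becomes sp2 in the next step.

Step 8
Reactants: 14 (6S,7R,11S)-7-[(benzyloxy)methyl]-4-(cyclopent-3-en-1-ylmethyl)-8,8-dimethyl-11-[(triethylsilyl)oxy]-2-oxaspiro[5.5]undecan-3-one (C4 epimers)
Product: 16 (6S,7R,11S)-7-[(benzyloxy)methyl]-4-(cyclopent-3-en-1-ylmethyl)-8,8-dimethyl-11-[(triethylsilyl)oxy]-2-oxaspiro[5.5]undec-4-en-3-one, via selenide 15 (not isolated)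
Conditions: LiN(iPr)2, THF, −78 °C; PhSeBr (1.0 equiv); then NaIO4, THF/MeOH/H2O, 0 → 23 °C
Reagents that add atoms: none
Why: α‑Selenenylation of the lactone enolate and selenoxide syn‑elimination toward the ring C9–H give the endocyclic C8=C9 enoate; periodate is used so the cyclopentene is not epoxidised.

Step 9
Reactants: 16 (6S,7R,11S)-7-[(benzyloxy)methyl]-4-(cyclopent-3-en-1-ylmethyl)-8,8-dimethyl-11-[(triethylsilyl)oxy]-2-oxaspiro[5.5]undec-4-en-3-one
Product: 18 (6S,7R,11S)-7-[(benzyloxy)methyl]-4-(cyclopent-3-en-1-ylmethyl)-8,8-dimethyl-3-oxo-2-oxaspiro[5.5]undec-4-en-11-yl acetate, via alcohol 17 (not isolated)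
Conditions: HF·pyridine, THF, 0 °C; then Ac2O, DMAP, pyridine, 23 °C
Reagents that add atoms: acetic anhydride, CC(=O)OC(C)=O
Why: Fluoride desilylation and acylation install the C1 acetate after the last lactone‑enolate step and before any other hydroxyl exists; C1 keeps its configuration.

Step 10
Reactants: 18 (6S,7R,11S)-7-[(benzyloxy)methyl]-4-(cyclopent-3-en-1-ylmethyl)-8,8-dimethyl-3-oxo-2-oxaspiro[5.5]undec-4-en-11-yl acetate
Product: 19 (6S,7R,11S)-7-[(benzyloxy)methyl]-8,8-dimethyl-3-oxo-4-[4-oxo-2-(2-oxoethyl)butyl]-2-oxaspiro[5.5]undec-4-en-11-yl acetate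
Conditions: O3, CH2Cl2, −78 °C (Sudan red endpoint); then PPh3, −78 → 23 °C
Reagents that add atoms: ozone, [O-][O+]=O
Why: Ozonolysis cleaves the electron‑rich cis‑disubstituted cyclopentene much faster than the conjugated trisubstituted lactone alkene, giving two identical CH2CHO arms, so C13 stays prochiral.

Step 11
Reactants: 19 (6S,7R,11S)-7-[(benzyloxy)methyl]-8,8-dimethyl-3-oxo-4-[4-oxo-2-(2-oxoethyl)butyl]-2-oxaspiro[5.5]undec-4-en-11-yl acetate
Product: 21 (1S,5R,8S,9S,10R,11S,13S,15S)-1-acetoxy-6-(benzyloxy)-11,15-dihydroxy-6,7-seco-17-norkauran-7,20-olide, via samarium enolate 20 (not isolated)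
Conditions: SmI2 (2.5 equiv, added over 1 h), THF, −78 → −40 °C; then aq NH4Cl
Reagents that add atoms: none
Why: Proposed new method: one‑electron reduction of either formyl arm gives a samarium ketyl (an acyl‑anion‑type radical anion) that adds to C9, the β‑carbon of the unsaturated lactone, joining two normally electrophilic carbons from the less hindered C1 face of ring A through a chair with the O–Sm group and the spectator CH2CHO arm equatorial (sets C9 and C11 and selects one of the two diastereotopic arms, fixing C13), and after a second electron transfer enolate 20 closes ring D by aldol addition to the remaining aldehyde on the only face the arm can reach (sets C8 and C15); closest known reaction type: SmI2 ketyl–olefin cyclisation/aldol cascades of aldehyde‑tethered α,β‑unsaturated lactones.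

Step 12
Reactants: 21 (1S,5R,8S,9S,10R,11S,13S,15S)-1-acetoxy-6-(benzyloxy)-11,15-dihydroxy-6,7-seco-17-norkauran-7,20-olide
Product: 22 (1S,5R,8S,9S,10R,11S,13S)-1-acetoxy-6-(benzyloxy)-11-hydroxy-15-oxo-6,7-seco-17-norkauran-7,20-olide
Conditions: Dess–Martin periodinane (1.05 equiv), pyridine, CH2Cl2, 0 °C
Reagents that add atoms: none
Why: Dess–Martin oxidation; the exo C15 hydroxyl on the convex face should exchange onto iodine faster than the axial C11 hydroxyl, which sits under the C15–C16 bridge next to C9 and its spiro ring.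

Step 13
Reactants: 22 (1S,5R,8S,9S,10R,11S,13S)-1-acetoxy-6-(benzyloxy)-11-hydroxy-15-oxo-6,7-seco-17-norkauran-7,20-olide
Product: 23 (1S,5R,8S,9S,10R,11S,13S)-1-acetoxy-6,11-dihydroxy-15-oxo-6,7-seco-17-norkauran-7,20-olide
Conditions: H2 (1 atm), Pd/C (10 wt%), EtOAc, 23 °C
Reagents that add atoms: none
Why: Hydrogenolysis of the benzyl ether is safe here because no alkene is present yet and the hindered ketone, lactone and acetate are inert.

Step 14
Reactants: 23 (1S,5R,8S,9S,10R,11S,13S)-1-acetoxy-6,11-dihydroxy-15-oxo-6,7-seco-17-norkauran-7,20-olide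
Product: 24 Maoyecrystal E, (1S,5R,8S,9S,10R,11S,13S)-1-acetoxy-6,11-dihydroxy-15-oxo-6,7-secokaur-16-en-7,20-olide
Conditions: (CH2O)n, PhNHMe·CF3CO2H, THF, 65 °C
Reagents that add atoms: formaldehyde (as paraformaldehyde), C=O
Why: Mannich‑type α‑methylenation under mildly acidic conditions; C16 is the only enolisable position next to C15 (C8 is quaternary), and free hydroxyls and the acetate are tolerated.

## Compound list

1 | 4,4-dimethylcyclohex-2-en-1-one | CC1(C)CCC(=O)C=C1 | starting material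
2 | benzyl chloromethyl ether | ClCOCc1ccccc1 | starting material
3 | (benzyloxymethyl)magnesium chloride | Cl[Mg]COCc1ccccc1 | intermediate (not isolated)
4 | chloromagnesium enolate of (S)-3-[(benzyloxy)methyl]-4,4-dimethylcyclohexanone | Cl[Mg]OC1=C[C@H](COCc2ccccc2)C(C)(C)CC1 | intermediate (not isolated)
5 | (3R,Z)-3-[(benzyloxy)methyl]-2-(hydroxymethylidene)-4,4-dimethylcyclohexan-1-one | O/C=C1\C(=O)CCC(C)(C)[C@H]1COCc1ccccc1 | intermediate
6 | methyl acrylate | C=CC(=O)OC | starting material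
7 | methyl 3-[(1S,6R)-6-[(benzyloxy)methyl]-1-formyl-5,5-dimethyl-2-oxocyclohexyl]propanoate | COC(=O)CC[C@]1(C=O)C(=O)CCC(C)(C)[C@H]1COCc1ccccc1 | intermediate
8 | methyl 3-[(1S,6R)-6-[(benzyloxy)methyl]-1-(hydroxymethyl)-5,5-dimethyl-2-oxocyclohexyl]propanoate | COC(=O)CC[C@]1(CO)C(=O)CCC(C)(C)[C@H]1COCc1ccccc1 | intermediate (not isolated)
9 | (6S,7R)-7-[(benzyloxy)methyl]-8,8-dimethyl-2-oxaspiro[5.5]undecane-3,11-dione | C1C[C@]2(COC1=O)C(=O)CCC(C)(C)[C@H]2COCc1ccccc1 | intermediate
10 | (6S,7R,11S)-7-[(benzyloxy)methyl]-11-hydroxy-8,8-dimethyl-2-oxaspiro[5.5]undecan-3-one | C1C[C@]2(COC1=O)[C@@H](O)CCC(C)(C)[C@H]2COCc1ccccc1 | intermediate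
11 | (6S,7R,11S)-7-[(benzyloxy)methyl]-8,8-dimethyl-11-[(triethylsilyl)oxy]-2-oxaspiro[5.5]undecan-3-one | C1C[C@]2(COC1=O)[C@@H](O[Si](CC)(CC)CC)CCC(C)(C)[C@H]2COCc1ccccc1 | intermediate
12 | cyclopent-3-en-1-ylmethanol | OCC1CC=CC1 | starting material
13 | 4-(iodomethyl)cyclopent-1-ene | ICC1CC=CC1 | intermediate
14 | (6S,7R,11S)-7-[(benzyloxy)methyl]-4-(cyclopent-3-en-1-ylmethyl)-8,8-dimethyl-11-[(triethylsilyl)oxy]-2-oxaspiro[5.5]undecan-3-one (C4 epimers) | C1=CCC(C1)CC2C[C@]3(COC2=O)[C@@H](O[Si](CC)(CC)CC)CCC(C)(C)[C@H]3COCc1ccccc1 | intermediate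
15 | 4-(phenylselanyl) derivative of 14 (C4 epimers) | C1=CCC(C1)CC2([Se]c4ccccc4)C[C@]3(COC2=O)[C@@H](O[Si](CC)(CC)CC)CCC(C)(C)[C@H]3COCc1ccccc1 | intermediate (not isolated)
16 | (6S,7R,11S)-7-[(benzyloxy)methyl]-4-(cyclopent-3-en-1-ylmethyl)-8,8-dimethyl-11-[(triethylsilyl)oxy]-2-oxaspiro[5.5]undec-4-en-3-one | C1=CCC(C1)CC2=C[C@]3(COC2=O)[C@@H](O[Si](CC)(CC)CC)CCC(C)(C)[C@H]3COCc1ccccc1 | intermediate
17 | (6S,7R,11S)-7-[(benzyloxy)methyl]-4-(cyclopent-3-en-1-ylmethyl)-11-hydroxy-8,8-dimethyl-2-oxaspiro[5.5]undec-4-en-3-one | C1=CCC(C1)CC2=C[C@]3(COC2=O)[C@@H](O)CCC(C)(C)[C@H]3COCc1ccccc1 | intermediate (not isolated)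
18 | (6S,7R,11S)-7-[(benzyloxy)methyl]-4-(cyclopent-3-en-1-ylmethyl)-8,8-dimethyl-3-oxo-2-oxaspiro[5.5]undec-4-en-11-yl acetate | C1=CCC(C1)CC2=C[C@]3(COC2=O)[C@@H](OC(C)=O)CCC(C)(C)[C@H]3COCc1ccccc1 | intermediate
19 | (6S,7R,11S)-7-[(benzyloxy)methyl]-8,8-dimethyl-3-oxo-4-[4-oxo-2-(2-oxoethyl)butyl]-2-oxaspiro[5.5]undec-4-en-11-yl acetate (symmetric dialdehyde) | O=CCC(CC=O)CC1=C[C@]2(COC1=O)[C@@H](OC(C)=O)CCC(C)(C)[C@H]2COCc1ccccc1 | intermediate
20 | bis(diiodosamarium) enolate–alkoxide after the first ring closure (C9–C11 formed; C8 enolate; C11–O–Sm; CH2CHO arm on C13 cis to O11) | O=CC[C@@H]1C[C@H](O[Sm](I)I)[C@@H]2C(C1)=C(O[Sm](I)I)OC[C@]23[C@@H](OC(C)=O)CCC(C)(C)[C@H]3COCc1ccccc1 | intermediate (not isolated)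
21 | (1S,5R,8S,9S,10R,11S,13S,15S)-1-acetoxy-6-(benzyloxy)-11,15-dihydroxy-6,7-seco-17-norkauran-7,20-olide | C1[C@H](O)[C@]23C[C@H]1C[C@H](O)[C@H]2[C@]1(COC3=O)[C@@H](OC(C)=O)CCC(C)(C)[C@H]1COCc1ccccc1 | intermediate
22 | (1S,5R,8S,9S,10R,11S,13S)-1-acetoxy-6-(benzyloxy)-11-hydroxy-15-oxo-6,7-seco-17-norkauran-7,20-olide | C1C(=O)[C@]23C[C@H]1C[C@H](O)[C@H]2[C@]1(COC3=O)[C@@H](OC(C)=O)CCC(C)(C)[C@H]1COCc1ccccc1 | intermediate
23 | (1S,5R,8S,9S,10R,11S,13S)-1-acetoxy-6,11-dihydroxy-15-oxo-6,7-seco-17-norkauran-7,20-olide | C1C(=O)[C@]23C[C@H]1C[C@H](O)[C@H]2[C@]1(COC3=O)[C@@H](OC(C)=O)CCC(C)(C)[C@H]1CO | intermediate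
24 | Maoyecrystal E | C=C1C(=O)[C@]23C[C@H]1C[C@H](O)[C@H]2[C@]1(COC3=O)[C@@H](OC(C)=O)CCC(C)(C)[C@H]1CO | target

## Step count and risks

Total steps: 14. Longest linear sequence: 13 (steps 1–5 and 7–14; step 6 makes iodide 13).

Steps most likely to fail:

**Step 11.** Pinacol coupling of the two formyl arms or poor arm selection could beat the ketyl–enoate/aldol cascade. Fallback, setting out from 18 and returning at 22: ozonolyse 18 in CH2Cl2/MeOH with NaHCO3 and treat the crude product with Ac2O/Et3N to obtain the terminally differentiated aldehyde methyl ester F4 (both C13 epimers). Treat it with SmI2 in THF at −78 °C, so that the single ketyl adds to C9 and the samarium enolate is then acylated by the ester arm (Claisen closure of ring D). The matched C13 epimer gives 22 directly, which gives up the desymmetrisation, caps the yield near half and bypasses 19–21.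

**Step 12.** The C11 hydroxyl may be oxidised as fast as the C15 hydroxyl. Fallback, setting out from 21 and returning at 22: treat 21 with catalytic DBU in THF to effect retro‑aldol cleavage of C8–C15, so that the freed aldehyde is captured by O11 as the bridged lactol F5. Oxidise it with PhI(OAc)2/TEMPO to the bridged δ‑lactone F6, in which O11 is masked and C15 is at the acyl level. LiN(SiMe3)2 in THF at −78 → 0 °C then gives the C8 enolate, which attacks C15 and releases O11 (Dieckmann‑type closure) to give 22. The C1 acetate is at risk with this base and the reaction must be kept cold.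

**Step 1.** An alkoxymethyl Grignard reagent has no precedent in the asymmetric copper‑catalysed addition. Fallback, setting out from 1 and returning at 5: add 3 to 1 with achiral CuBr·SMe2 and Me3SiCl to give the racemic trimethylsilyl enol ether F1. Dehydrogenate it with Pd(OAc)2 in MeCN (Saegusa–Ito) to 3-[(benzyloxy)methyl]-4,4-dimethylcyclohex-2-en-1-one F2. Set C5 by asymmetric copper hydride conjugate reduction (Cu(OAc)2, (R)-DTBM-SEGPHOS, Ph2SiH2), which gives the diphenylsilyl enol ether F3. Cleave it with MeLi and formylate the lithium enolate with HCO2Et to give 5.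

## Further compounds

F1 | step 1 | rac-{[3-[(benzyloxy)methyl]-4,4-dimethylcyclohex-1-en-1-yl]oxy}trimethylsilane | C[Si](C)(C)OC1=CC(COCc2ccccc2)C(C)(C)CC1
F2 | step 1 | 3-[(benzyloxy)methyl]-4,4-dimethylcyclohex-2-en-1-one | O=C1C=C(COCc2ccccc2)C(C)(C)CC1
F3 | step 1 | {[(3S)-3-[(benzyloxy)methyl]-4,4-dimethylcyclohex-1-en-1-yl]oxy}diphenylsilane | [SiH](c1ccccc1)(c1ccccc1)OC1=C[C@H](COCc2ccccc2)C(C)(C)CC1
F4 | step 11 | methyl 4-[(6S,7R,11S)-11-acetoxy-7-[(benzyloxy)methyl]-8,8-dimethyl-3-oxo-2-oxaspiro[5.5]undec-4-en-4-yl]-3-(2-oxoethyl)butanoate (both C3 epimers) | COC(=O)CC(CC=O)CC1=C[C@]2(COC1=O)[C@@H](OC(C)=O)CCC(C)(C)[C@H]2COCc1ccccc1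
F5 | step 12 | bridged lactol of the retro-aldol aldehyde (C8–C15 bond absent; O11–C15 hemiacetal; H8 cis to H9; both anomers) | OC1C[C@@H]2C[C@H](O1)[C@@H]3[C@H](C2)C(=O)OC[C@]34[C@@H](OC(C)=O)CCC(C)(C)[C@H]4COCc1ccccc1
F6 | step 12 | bridged 15,11-lactone (C8–C15 bond absent; C15 carboxyl esterified by O11; H8 cis to H9) | O=C1C[C@@H]2C[C@H](O1)[C@@H]3[C@H](C2)C(=O)OC[C@]34[C@@H](OC(C)=O)CCC(C)(C)[C@H]4COCc1ccccc1
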